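20.8 mM of the 50 mM of J charged in gamma stands neither as E nor as Z at 2.00 h, and the dispute over this flask starts there.

all flasks: G 0.12 mM
- gamma: J 0.050 M; run made earlier
- theta: J 0.20 M; run made earlier
- flask: J 0.10 M; time 3.0 h

| run | time / h | Z / % | E / % |
|---|---|---|---|
| gamma | 0.833 | 8.1 | 62.9 |
| gamma | 2.00 | 18.6 | 39.7 |
| gamma | 2.50 | 21.5 | 31.3 |
| gamma | 4.00 | 22.9 | 20.0 |
| theta | 0.250 | 0.6 | 9.0 |
| theta | 0.667 | 2.0 | 14.7 |
| theta | 1.50 | 3.5 | 15.9 |
| theta | 4.00 | 10.5 | 16.7 |

(readings scatter by 0.5 percentage points)
- as a solid, counted per litre of solution: J
- the numbers in the tables scatter with a standard deviation of 0.5 percentage points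
- at the start none of J is in solution
- E means what is dissolved; the solid is not counted in it
- E is what J becomes in solution
* Z at 3.0 h, in percent of the J charged
* concentration of E in solution at 3.0 h, in percent of saturation

For solid J, the limiting reagent, I write a plain balance that holds while solid stands: solid left = charge − [E] − drain × time. The forecaster reads gamma's later decline as “a side loss of about 5 mM/h” and forecasts, for the flask, Z at 15.5 % and [E] at 95 % of saturation.

I read it differently. Theta's [E] reads 33.4 mM at 4.00 h, while gamma's has dropped to 19.9 mM at 2.00 h, so I take it that solid no longer feeds gamma. The missing amount is then side loss, 10.4 mM/h on average. Adding theta's Z rate of 5.25 mM/h gives the drain, the J per hour leaving the dissolved pool while [E] holds its plateau: 15.7 mM/h.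

For the flask, my balance leaves 19.6 mM of solid at 3.0 h, so we agree on solid remaining, and I also expect Z near 15.8 %. We part on [E]. I take the plateau as a steady state, with dissolution matching the drain. Theta's early rise, read towards that plateau, gives a relaxation constant of 3.10 /h, which by my reckoning puts saturation above the plateau by drain/constant and [E] in the flask at 86.8 % of saturation.

The flask gives Z 16.2 % and [E] at 77.8 % of saturation.

    D + G ⇌ X + G, rate k1*[G]*[D] forward; the back reaction follows from the equilibrium constant (K = 0.0790, k = 1730 /M/h)
    E ⇌ Z (K = 1.56, k = 0.247 /h)
    J ⇌ E, rate k3*(cs3 - [E]) while solid is left; crystals form when [E] > cs3 (solubility = 43.0 mM, k = 2.38 /h)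
    Z ⇌ D (K = 1.51, k = 0.0868 /h)
    X + G ⇌ E + G, rate k5*[G]*[X] forward; the back reaction follows from the equilibrium constant (k = 53.8 /M/h)
    2 E → L (k = 7.50 /M/h)

At 3.00 h in the flask, E goes to L twice as fast as to Z, forward steps taken (2.0), and the amounts standing there put the drain, on average up to that time, at 20.2 mM/h, more than the 15.7 mM/h reckoned, with 6.06 mM of J still solid. In the neighbour flask with 0.17 M of J, read at the same time, my drain leaves 52.6 % of the charge solid against a simulated 44.7 %, and a steady Z rate, the forecast's view, taken at my rate from theta, gives 9.26 % in that flask, where solid stands, against a simulated 9.55 %.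

The runs were computed for an exercise; the scatter is artificial.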